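**Retrosynthetic overview**

1. The target is a cis-3,4-disubstituted oxolane (ring atoms O1, C2, C3 carrying the benzyl group, C4 carrying the aryl carbinol, C5). The last operations are O-debenzylation and radical removal of a temporary nitro group on C3, which sets C3.
2. Key disconnection: O1–C2 and C3–C4 together, a formal (3+2) annulation of a trans-3-aryl-2,3-epoxy alcohol (three-atom unit O1–C5–C4) with a 2-benzylnitroethene (two-atom unit C2=C3). The oxolane is the only ring and is closed in this step.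
3. Enabling feature: O1–C5–C4–CH(OH)Ar is a 2,3-epoxy alcohol opened at its inner carbon (C4 and the carbinol carbon are a masked trans-epoxide, O1 its primary alkoxide). C3 is a CH between C4 and the O1-bound C2 methylene, so one nitro group on C3 makes C2 electrophilic, makes C3 nucleophilic, and later leaves as a radical.
4. Both partners derive from 3-(benzyloxy)-4-methoxybenzaldehyde: olefination, reduction and Shi epoxidation give the epoxy alcohol; Henry condensation, reduction, hydroxymethylation and dehydration give the nitroalkene.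

Key step: step 8

Remark: the ring locants O1 and C2 to C5 defined above are used in the text; the systematic names follow IUPAC numbering, in which the carbinol-bearing ring carbon is C3. Compound 1 is taken as a catalogue compound.

**Route**

Step 1
Reactants: 1 3-(benzyloxy)-4-methoxybenzaldehyde
Product: 2 ethyl (2E)-3-[3-(benzyloxy)-4-methoxyphenyl]prop-2-enoate
Conditions: (EtO)2P(O)CH2CO2Et, NaH, THF, 0 °C to rt
Reagents that add atoms: triethyl phosphonoacetate, CCOC(=O)CP(=O)(OCC)OCC
Why: Horner–Wadsworth–Emmons olefination of an aromatic aldehyde with a stabilised phosphonate should give the (E)-cinnamate selectively.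

Step 2
Reactants: 2 ethyl (2E)-3-[3-(benzyloxy)-4-methoxyphenyl]prop-2-enoate
Product: 3 (2E)-3-[3-(benzyloxy)-4-methoxyphenyl]prop-2-en-1-ol
Conditions: iBu2AlH (2.5 equiv), CH2Cl2, -78 °C; Rochelle salt work-up
Reagents that add atoms: none
Why: 1,2-reduction of the conjugated ester by iBu2AlH at low temperature should give the allylic alcohol without touching the alkene, the benzyl ether or the arene.

Step 3
Reactants: 3 (2E)-3-[3-(benzyloxy)-4-methoxyphenyl]prop-2-en-1-ol
Product: 4 [(2R,3R)-3-[3-(benzyloxy)-4-methoxyphenyl]oxiran-2-yl]methanol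
Conditions: D-fructose-derived Shi ketone (30 mol%), KHSO5 (Oxone), K2CO3, Bu4NHSO4, MeCN/CH2(OMe)2/aq. Na2B4O7 buffer, 0 °C
Reagents that add atoms: potassium peroxymonosulfate, [K+].[O-]S(=O)(=O)OO
Why: Shi asymmetric epoxidation delivers oxygen from the chiral dioxirane through a spiro transition state to one face of the trans-disubstituted electron-rich styrenyl alkene, which should give the (2R,3R)-epoxide, and its buffered basic medium spares the acid-labile para-alkoxyphenyl oxirane.

Step 4
Reactants: 1 3-(benzyloxy)-4-methoxybenzaldehyde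
Product: 5 2-(benzyloxy)-1-methoxy-4-[(E)-2-nitroethenyl]benzene
Conditions: MeNO2, NH4OAc, AcOH, 100 °C
Reagents that add atoms: nitromethane, C[N+](=O)[O-]
Why: Henry (nitroaldol) condensation with in situ dehydration should give the (E)-β-nitrostyrene.

Step 5
Reactants: 5 2-(benzyloxy)-1-methoxy-4-[(E)-2-nitroethenyl]benzene
Product: 6 2-(benzyloxy)-1-methoxy-4-(2-nitroethyl)benzene
Conditions: NaBH4, silica gel, CHCl3/iPrOH, rt
Reagents that add atoms: none
Why: conjugate hydride reduction of the nitroalkene by NaBH4 stops at the nitroalkane and leaves the nitro group and the benzyl ether intact.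

Step 6
Reactants: 6 2-(benzyloxy)-1-methoxy-4-(2-nitroethyl)benzene
Product: 7 3-[3-(benzyloxy)-4-methoxyphenyl]-2-nitropropan-1-ol (racemic)
Conditions: 37% aq. CH2O (1.05 equiv), Et3N (cat.), iPrOH, rt
Reagents that add atoms: formaldehyde, C=O
Why: base-catalysed Henry addition of the primary nitroalkane to about one equivalent of formaldehyde should give the mono(hydroxymethyl) adduct, whose stereocentre is destroyed in the next step.

Step 7
Reactants: 7 3-[3-(benzyloxy)-4-methoxyphenyl]-2-nitropropan-1-ol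
Product: 9 2-(benzyloxy)-1-methoxy-4-(2-nitroprop-2-en-1-yl)benzene, via methanesulfonate ester 8 (not isolated)
Conditions: MsCl, Et3N, CH2Cl2, -40 to 0 °C; used at once
Reagents that add atoms: none
Why: mesylation of the β-nitro alcohol followed by E1cB elimination through the nitronate can only place the double bond between the nitro-bearing carbon and the former carbinol carbon, giving the 1,1-disubstituted nitroalkene.

Step 8
Reactants: 4 [(2R,3R)-3-[3-(benzyloxy)-4-methoxyphenyl]oxiran-2-yl]methanol; 9 2-(benzyloxy)-1-methoxy-4-(2-nitroprop-2-en-1-yl)benzene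
Product: 12 (S)-[3-(benzyloxy)-4-methoxyphenyl]{(3S)-4-[3-(benzyloxy)-4-methoxybenzyl]-4-nitrooxolan-3-yl}methanol (both epimers at the nitro-bearing carbon), via potassium alkoxide 10 (not isolated), via potassium nitronate 11 (not isolated)
Conditions: KN(SiMe3)2 (1.0 equiv), THF, -78 °C; then 9, -78 to 0 °C; then DMSO, 40 °C; aq. NH4Cl
Reagents that add atoms: none
Why: Proposed new method: the potassium alkoxide of 4 adds to the unsubstituted terminus of nitroalkene 9 (oxa-Michael addition, O1–C2 bond), and the fully substituted nitronate carbon then opens the tethered epoxide at its proximal carbon by a 5-exo-tet SN2 displacement (C3–C4 bond); the closest known reaction types are Michael-initiated ring closures of 2-haloalkoxides onto acceptors to give tetrahydrofurans and intramolecular openings of epoxides by nitronates and other stabilised carbanions. The oxolane is the only ring closed, in the exo mode, with the three-atom tether O1–C5–C4 inside the new ring and the breaking epoxide C–O bond outside it. C4 is set by stereospecific inversion at the attacked epoxide carbon and the carbinol carbon keeps the configuration from the Shi epoxidation, so the trans-(2R,3R)-epoxide maps onto the (S)-carbinol and (S)-ring carbon of the target; the nitro-bearing C3 forms without control, which does not matter because it becomes a planar radical in step 9. The step needs attack at the proximal rather than the benzylic epoxide carbon (6-endo), which the collinear 5-exo trajectory and the absence of a Lewis acid (potassium counter-ion, DMSO) should secure, and C- rather than O-alkylation of the nitronate, which follows because O-attack would need a seven-membered ring. Adding 9 to preformed alkoxide at low temperature should consume the nitroalkene before base can isomerise or oligomerise it.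

Step 9
Reactants: 12 (S)-[3-(benzyloxy)-4-methoxyphenyl]{(3S)-4-[3-(benzyloxy)-4-methoxybenzyl]-4-nitrooxolan-3-yl}methanol
Product: 13 (S)-[3-(benzyloxy)-4-methoxyphenyl]{(3S,4R)-4-[3-(benzyloxy)-4-methoxybenzyl]oxolan-3-yl}methanol
Conditions: Bu3SnH (3 equiv), AIBN (0.3 equiv), toluene, 100 °C
Reagents that add atoms: none
Why: radical denitration of the tertiary nitro group gives a planar tertiary C3 radical from either epimer, and hydrogen-atom transfer from Bu3SnH to the ring face opposite the bulky neighbouring hydroxy(aryl)methyl group should place the benzyl group cis to it and set the (R)-configured ring carbon.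

Step 10
Reactants: 13 (S)-[3-(benzyloxy)-4-methoxyphenyl]{(3S,4R)-4-[3-(benzyloxy)-4-methoxybenzyl]oxolan-3-yl}methanol
Product: 14 5-{(S)-hydroxy[(3S,4R)-4-(3-hydroxy-4-methoxybenzyl)oxolan-3-yl]methyl}-2-methoxyphenol
Conditions: H2 (1 atm), Pd/C (10%), EtOAc, rt
Reagents that add atoms: none
Why: hydrogenolysis of the two aryl benzyl ethers over palladium on carbon under neutral conditions should be much faster than cleavage of the secondary benzylic alcohol, which needs acid activation, so the target should be released with all three stereocentres untouched.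

**Compound list**

1 | 3-(benzyloxy)-4-methoxybenzaldehyde | O=Cc1ccc(OC)c(OCc2ccccc2)c1 | starting material
2 | ethyl (2E)-3-[3-(benzyloxy)-4-methoxyphenyl]prop-2-enoate | CCOC(=O)/C=C/c1ccc(OC)c(OCc2ccccc2)c1 | intermediate
3 | (2E)-3-[3-(benzyloxy)-4-methoxyphenyl]prop-2-en-1-ol | OC/C=C/c1ccc(OC)c(OCc2ccccc2)c1 | intermediate
4 | [(2R,3R)-3-[3-(benzyloxy)-4-methoxyphenyl]oxiran-2-yl]methanol | OC[C@H]1O[C@@H]1c1ccc(OC)c(OCc2ccccc2)c1 | intermediate
5 | 2-(benzyloxy)-1-methoxy-4-[(E)-2-nitroethenyl]benzene | [O-][N+](=O)/C=C/c1ccc(OC)c(OCc2ccccc2)c1 | intermediate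
6 | 2-(benzyloxy)-1-methoxy-4-(2-nitroethyl)benzene | [O-][N+](=O)CCc1ccc(OC)c(OCc2ccccc2)c1 | intermediate
7 | 3-[3-(benzyloxy)-4-methoxyphenyl]-2-nitropropan-1-ol (racemic) | OCC(Cc1ccc(OC)c(OCc2ccccc2)c1)[N+](=O)[O-] | intermediate
8 | 3-[3-(benzyloxy)-4-methoxyphenyl]-2-nitropropyl methanesulfonate (racemic, not isolated) | CS(=O)(=O)OCC(Cc1ccc(OC)c(OCc2ccccc2)c1)[N+](=O)[O-] | intermediate
9 | 2-(benzyloxy)-1-methoxy-4-(2-nitroprop-2-en-1-yl)benzene | C=C(Cc1ccc(OC)c(OCc2ccccc2)c1)[N+](=O)[O-] | intermediate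
10 | potassium [(2R,3R)-3-[3-(benzyloxy)-4-methoxyphenyl]oxiran-2-yl]methanolate (not isolated) | [K+].[O-]C[C@H]1O[C@@H]1c1ccc(OC)c(OCc2ccccc2)c1 | intermediate
11 | potassium nitronate of 2-(benzyloxy)-4-[3-{[(2R,3R)-3-[3-(benzyloxy)-4-methoxyphenyl]oxiran-2-yl]methoxy}-2-nitropropyl]-1-methoxybenzene (not isolated) | [K+].[O-][N+]([O-])=C(Cc1ccc(OC)c(OCc2ccccc2)c1)COC[C@H]1O[C@@H]1c1ccc(OC)c(OCc2ccccc2)c1 | intermediate
12 | (S)-[3-(benzyloxy)-4-methoxyphenyl]{(3S)-4-[3-(benzyloxy)-4-methoxybenzyl]-4-nitrooxolan-3-yl}methanol (both epimers at the nitro-bearing carbon) | COc1ccc(CC2(COC[C@H]2[C@H](O)c2ccc(OC)c(OCc3ccccc3)c2)[N+](=O)[O-])cc1OCc1ccccc1 | intermediate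
13 | (S)-[3-(benzyloxy)-4-methoxyphenyl]{(3S,4R)-4-[3-(benzyloxy)-4-methoxybenzyl]oxolan-3-yl}methanol | COc1ccc(C[C@H]2COC[C@H]2[C@H](O)c2ccc(OC)c(OCc3ccccc3)c2)cc1OCc1ccccc1 | intermediate
14 | 5-{(S)-hydroxy[(3S,4R)-4-(3-hydroxy-4-methoxybenzyl)oxolan-3-yl]methyl}-2-methoxyphenol | COc1ccc(C[C@H]2COC[C@H]2[C@H](O)c2ccc(OC)c(O)c2)cc1O | target

**Step count and risks**

Total step count: 10. Longest linear sequence: 7 steps (steps 4 to 10).

Steps most likely to fail:

1. Step 8 (Proposed new method). C-alkylation of the hindered, disubstituted nitronate by the epoxide may be too slow, so that retro-oxa-Michael cleavage, oligomerisation of released nitroalkene or opening at the benzylic epoxide carbon takes over. The fallback uses a ketone as the activating group, isolates the conjugate adduct, and sets C3 by hydrogenation; it sets out from 1 and 4 and comes back at 14. Aldehyde 1 and CH2=CHMgBr give 1-[3-(benzyloxy)-4-methoxyphenyl]prop-2-en-1-ol F1, and MnO2 oxidation gives 1-[3-(benzyloxy)-4-methoxyphenyl]prop-2-en-1-one F2. Oxa-Michael addition of 4 to F2 with catalytic KOtBu gives 1-[3-(benzyloxy)-4-methoxyphenyl]-3-{[(2R,3R)-3-[3-(benzyloxy)-4-methoxyphenyl]oxiran-2-yl]methoxy}propan-1-one F3. LiN(SiMe3)2 then closes the ring by intramolecular 5-exo alkylation of the ketone enolate by the epoxide to give [3-(benzyloxy)-4-methoxyphenyl]{(4S)-4-[(S)-[3-(benzyloxy)-4-methoxyphenyl](hydroxy)methyl]oxolan-3-yl}methanone F4 as a mixture of C3 epimers. TBSCl and imidazole give [3-(benzyloxy)-4-methoxyphenyl]{(4S)-4-[(S)-[3-(benzyloxy)-4-methoxyphenyl]{[tert-butyl(dimethyl)silyl]oxy}methyl]oxolan-3-yl}methanone F5. KN(SiMe3)2 and PhNTf2 give [3-(benzyloxy)-4-methoxyphenyl]{(4S)-4-[(S)-[3-(benzyloxy)-4-methoxyphenyl]{[tert-butyl(dimethyl)silyl]oxy}methyl]oxolan-3-ylidene}methyl trifluoromethanesulfonate F6. Reduction with Pd(OAc)2, PPh3, HCO2H and Bu3N gives tert-butyl{(S)-[3-(benzyloxy)-4-methoxyphenyl][(3S)-4-{[3-(benzyloxy)-4-methoxyphenyl]methylidene}oxolan-3-yl]methoxy}dimethylsilane F7. Hydrogenation over Pd/C should add hydrogen to the exocyclic alkene from the face opposite the silyloxybenzyl group (cis C3) and remove both benzyl ethers to give 5-{(S)-{[tert-butyl(dimethyl)silyl]oxy}[(3S,4R)-4-(3-hydroxy-4-methoxybenzyl)oxolan-3-yl]methyl}-2-methoxyphenol F8. Bu4NF then gives 14.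

2. Step 9. Hydrogen-atom transfer to the planar C3 radical may show poor facial selectivity and deliver much of the trans isomer. The fallback replaces the free carbinol by a removable bulky shielding group as the control element; it sets out from 12 and comes back at 13. TBSCl and imidazole convert 12 into tert-butyl{(S)-[3-(benzyloxy)-4-methoxyphenyl][(3S)-4-{[3-(benzyloxy)-4-methoxyphenyl]methyl}-4-nitrooxolan-3-yl]methoxy}dimethylsilane F9. Denitration with Bu3SnH and AIBN, now with the larger silyloxybenzyl group blocking one face, should give tert-butyl{(S)-[3-(benzyloxy)-4-methoxyphenyl][(3S,4R)-4-{[3-(benzyloxy)-4-methoxyphenyl]methyl}oxolan-3-yl]methoxy}dimethylsilane F10. Bu4NF then gives 13.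

3. Step 7. The 1,1-disubstituted nitroalkene may isomerise into conjugation with the arene or oligomerise during elimination and isolation. The fallback avoids isolating it; it sets out from 7 and comes back at 12. Acylation of 7 with pivaloyl chloride and pyridine gives the bench-stable 3-[3-(benzyloxy)-4-methoxyphenyl]-2-nitropropyl 2,2-dimethylpropanoate F11. F11 is added to alkoxide 10 in the presence of a second equivalent of KN(SiMe3)2, so that 9 is formed by E1cB loss of pivalate only in the presence of the alkoxide, is trapped as nitronate 11, and cyclises to 12 as in step 8.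

**Further compounds**

F1 | step 8 | 1-[3-(benzyloxy)-4-methoxyphenyl]prop-2-en-1-ol (racemic) | C=CC(O)c1ccc(OC)c(OCc2ccccc2)c1
F2 | step 8 | 1-[3-(benzyloxy)-4-methoxyphenyl]prop-2-en-1-one | C=CC(=O)c1ccc(OC)c(OCc2ccccc2)c1
F3 | step 8 | 1-[3-(benzyloxy)-4-methoxyphenyl]-3-{[(2R,3R)-3-[3-(benzyloxy)-4-methoxyphenyl]oxiran-2-yl]methoxy}propan-1-one | O=C(CCOC[C@H]1O[C@@H]1c1ccc(OC)c(OCc2ccccc2)c1)c1ccc(OC)c(OCc2ccccc2)c1
F4 | step 8 | [3-(benzyloxy)-4-methoxyphenyl]{(4S)-4-[(S)-[3-(benzyloxy)-4-methoxyphenyl](hydroxy)methyl]oxolan-3-yl}methanone (C3 epimers) | O=C(C1COC[C@H]1[C@H](O)c1ccc(OC)c(OCc2ccccc2)c1)c1ccc(OC)c(OCc2ccccc2)c1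
F5 | step 8 | [3-(benzyloxy)-4-methoxyphenyl]{(4S)-4-[(S)-[3-(benzyloxy)-4-methoxyphenyl]{[tert-butyl(dimethyl)silyl]oxy}methyl]oxolan-3-yl}methanone (C3 epimers) | O=C(C1COC[C@H]1[C@H](O[Si](C)(C)C(C)(C)C)c1ccc(OC)c(OCc2ccccc2)c1)c1ccc(OC)c(OCc2ccccc2)c1
F6 | step 8 | [3-(benzyloxy)-4-methoxyphenyl]{(4S)-4-[(S)-[3-(benzyloxy)-4-methoxyphenyl]{[tert-butyl(dimethyl)silyl]oxy}methyl]oxolan-3-ylidene}methyl trifluoromethanesulfonate (alkene isomers) | O=S(=O)(OC(=C1COC[C@H]1[C@H](O[Si](C)(C)C(C)(C)C)c1ccc(OC)c(OCc2ccccc2)c1)c1ccc(OC)c(OCc2ccccc2)c1)C(F)(F)F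
F7 | step 8 | tert-butyl{(S)-[3-(benzyloxy)-4-methoxyphenyl][(3S)-4-{[3-(benzyloxy)-4-methoxyphenyl]methylidene}oxolan-3-yl]methoxy}dimethylsilane (alkene isomers) | C(=C1COC[C@H]1[C@H](O[Si](C)(C)C(C)(C)C)c1ccc(OC)c(OCc2ccccc2)c1)c1ccc(OC)c(OCc2ccccc2)c1
F8 | step 8 | 5-{(S)-{[tert-butyl(dimethyl)silyl]oxy}[(3S,4R)-4-(3-hydroxy-4-methoxybenzyl)oxolan-3-yl]methyl}-2-methoxyphenol | COc1ccc(C[C@H]2COC[C@H]2[C@H](O[Si](C)(C)C(C)(C)C)c2ccc(OC)c(O)c2)cc1O
F9 | step 9 | tert-butyl{(S)-[3-(benzyloxy)-4-methoxyphenyl][(3S)-4-{[3-(benzyloxy)-4-methoxyphenyl]methyl}-4-nitrooxolan-3-yl]methoxy}dimethylsilane (both epimers at the nitro-bearing carbon) | COc1ccc(CC2(COC[C@H]2[C@H](O[Si](C)(C)C(C)(C)C)c2ccc(OC)c(OCc3ccccc3)c2)[N+](=O)[O-])cc1OCc1ccccc1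
F10 | step 9 | tert-butyl{(S)-[3-(benzyloxy)-4-methoxyphenyl][(3S,4R)-4-{[3-(benzyloxy)-4-methoxyphenyl]methyl}oxolan-3-yl]methoxy}dimethylsilane | COc1ccc(C[C@H]2COC[C@H]2[C@H](O[Si](C)(C)C(C)(C)C)c2ccc(OC)c(OCc3ccccc3)c2)cc1OCc1ccccc1
F11 | step 7 | 3-[3-(benzyloxy)-4-methoxyphenyl]-2-nitropropyl 2,2-dimethylpropanoate (racemic) | CC(C)(C)C(=O)OCC(Cc1ccc(OC)c(OCc2ccccc2)c1)[N+](=O)[O-]
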